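## Retrosynthetic overview

1. Locants (xanthanolide convention): the cycloheptane is C1 [C(OH), carries the crotonoyl chain C2(=O)–C3=C4–C15], C5 (O‑acyl), C6 (lactone O), C7, C8 (CH2), C9 (CHOH), C10 (CHCH3). The γ‑lactone ring is O–C6–C7–C11(=C13H2)–C12(=O).
2. The last disconnection is C7–C8 of the cycloheptane, by retro‑SH2'. The enabling feature is the allyl triad C7–C11=C13 of the lactone ring (ring‑fusion CH next to the exocyclic methylene, conjugated with C12=O), beside the unsubstituted C8H2 flanked by the C9 carbinol. The cis‑fused bicycle unfolds to a flat 3‑(phenylsulfonylmethyl)butenolide (C7=C11–C13–SO2Ph) whose C6 carries an open chain ending in a C8/C9 iodohydrin, so two electrophilic carbons (C8–I and the Michael carbon C7) are joined through a radical.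
3. C5–C6 comes from a chelate‑controlled vinylogous Mukaiyama aldol. The nucleophile is a 2‑silyloxyfuran (the γ‑lactone ring in aromatic disguise, made from α‑methylene‑γ‑butyrolactone) and the electrophile is an α‑hydroxy‑α‑crotonoyl aldehyde. The C5 ester follows by acylation.
4. The aldehyde comes from a temporary α‑methylene‑γ‑lactone, O–C9–C10–C1(=C5H2)–C2(=O). It is built by Sharpless epoxidation of crotyl alcohol, alkynylalane opening, Pd cyclocarbonylation and face‑selective dihydroxylation (sets C1). The ring is then opened with propenyllithium (brings in C3, C4, C15).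
5. Ring order: temporary lactone (made, then opened), then the γ‑lactone ring (furan/butenolide), then the cycloheptane last.

Key step: step 16

Remark: all γ‑hydroxy ketones of the route, the target included, are drawn in the open form. A reversible five‑membered hemiketal (C9–O–C2) is assumed not to interfere.

## Route

Step 1
Reactants: 1 (E)-but-2-en-1-ol
Product: 2 [(2R,3R)-3-methyloxiran-2-yl]methanol
Conditions: Ti(OiPr)4 (cat.), D-(−)-DIPT (cat.), t-BuOOH, 4 Å MS, CH2Cl2, −20 °C
Reagents that add atoms: tert-butyl hydroperoxide, CC(C)(C)OO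
Why: Sharpless asymmetric epoxidation, in which the D-(−)-tartrate/titanium complex delivers oxygen to the face of the E-allylic alcohol that gives the (2R,3R)-trans-epoxide and so fixes C9 and, after later inversion, C10.

Step 2
Reactants: 2 [(2R,3R)-3-methyloxiran-2-yl]methanol; 3 ethynyl(trimethyl)silane
Product: 4 (2S,3R)-3-methyl-5-(trimethylsilyl)pent-4-yne-1,2-diol
Conditions: 3, n-BuLi, toluene, 0 °C; Et2AlCl; then 2, 0 °C → rt; aq. HCl work-up
Reagents that add atoms: none
Why: Hydroxyl-directed SN2 opening of a 2,3-epoxy alcohol by an alkynylalane at the distal carbon, where inversion at the methyl-bearing carbon gives the syn C9-OH/C10-CH3 array and brings in C1 and C5.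

Step 3
Reactants: 4 (2S,3R)-3-methyl-5-(trimethylsilyl)pent-4-yne-1,2-diol
Product: 5 (2S,3R)-3-methylpent-4-yne-1,2-diol
Conditions: K2CO3 (cat.), MeOH, rt
Reagents that add atoms: none
Why: Base-catalysed methanolysis of the C(sp)–Si bond (protiodesilylation) frees the terminal alkyne and touches no stereocentre.

Step 4
Reactants: 5 (2S,3R)-3-methylpent-4-yne-1,2-diol
Product: 6 (2S,3R)-1-[(tert-butyldimethylsilyl)oxy]-3-methylpent-4-yn-2-ol
Conditions: TBSCl, imidazole, CH2Cl2, 0 °C
Reagents that add atoms: tert-butyldimethylsilyl chloride, CC(C)(C)[Si](C)(C)Cl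
Why: Selective silylation of the less hindered primary hydroxyl (C8–OH) keeps the secondary C9 hydroxyl free for the lactonisation.

Step 5
Reactants: 6 (2S,3R)-1-[(tert-butyldimethylsilyl)oxy]-3-methylpent-4-yn-2-ol
Product: 7 (4R,5S)-5-{[(tert-butyldimethylsilyl)oxy]methyl}-4-methyl-3-methylideneoxolan-2-one (4,5-cis)
Conditions: PdCl2 (cat.), PPh3, SnCl2 (cat.), CO (7 bar), MeCN, 70 °C
Reagents that add atoms: carbon monoxide, [C-]#[O+]
Why: Palladium-catalysed cyclocarbonylation of a homopropargylic alcohol (Markovnikov hydroalkoxycarbonylation) builds the temporary α-methylene-γ-lactone with C2 coming from CO and with retention at both stereocentres, so that CH3 and CH2OTBS are cis.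

Step 6
Reactants: 7 (4R,5S)-5-{[(tert-butyldimethylsilyl)oxy]methyl}-4-methyl-3-methylideneoxolan-2-one
Product: 8 (3S,4S,5S)-5-{[(tert-butyldimethylsilyl)oxy]methyl}-3-hydroxy-3-(hydroxymethyl)-4-methyloxolan-2-one (CH2OH, CH3 and CH2OTBS all cis)
Conditions: OsO4 (cat.), NMO, acetone–H2O, rt
Reagents that add atoms: osmium tetroxide (catalytic oxygen carrier), O=[Os](=O)(=O)=O; N-methylmorpholine N-oxide, C[N+]1([O-])CCOCC1; water, O
Why: Upjohn dihydroxylation, in which osmium tetroxide adds to the exocyclic alkene from the lactone face opposite to the cis methyl and silyloxymethyl groups and thereby sets C1 with its hydroxyl trans and the new CH2OH (C5) cis to them.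

Step 7
Reactants: 8 (3S,4S,5S)-5-{[(tert-butyldimethylsilyl)oxy]methyl}-3-hydroxy-3-(hydroxymethyl)-4-methyloxolan-2-one
Product: 9 (3S,4S,5S)-5-{[(tert-butyldimethylsilyl)oxy]methyl}-3-hydroxy-4-methyl-3-{[(triethylsilyl)oxy]methyl}oxolan-2-one
Conditions: TESCl, imidazole, CH2Cl2, −20 °C
Reagents that add atoms: chlorotriethylsilane, CC[Si](Cl)(CC)CC
Why: Chemoselective silylation of the primary over the tertiary hydroxyl masks C5–OH against retro-aldol loss of formaldehyde in the strongly basic next step.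

Step 8
Reactants: 9 (3S,4S,5S)-5-{[(tert-butyldimethylsilyl)oxy]methyl}-3-hydroxy-4-methyl-3-{[(triethylsilyl)oxy]methyl}oxolan-2-one; 10 (E)-1-bromoprop-1-ene
Product: 12 (2E,5S,6S,7S)-8-[(tert-butyldimethylsilyl)oxy]-5-hydroxy-6-methyl-7-[(triethylsilyl)oxy]-5-{[(triethylsilyl)oxy]methyl}oct-2-en-4-one, via hydroxy enone 11 (not isolated)
Conditions: 10, t-BuLi, Et2O, −78 °C; then 9, THF, −78 °C; H2O; crude 11: TESCl, imidazole, DMAP (cat.), CH2Cl2, 0 °C
Reagents that add atoms: chlorotriethylsilane, CC[Si](Cl)(CC)CC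
Why: Halogen–lithium exchange with retention of the E geometry and 1,2-addition of the alkenyllithium to the γ-lactone, whose lithium hemiketal persists at −78 °C and so stops at the ketone stage, open the temporary ring to the crotonoyl ketone, after which the freed secondary C9 hydroxyl is silylated in preference to the tertiary one.

Step 9
Reactants: 12 (2E,5S,6S,7S)-8-[(tert-butyldimethylsilyl)oxy]-5-hydroxy-6-methyl-7-[(triethylsilyl)oxy]-5-{[(triethylsilyl)oxy]methyl}oct-2-en-4-one
Product: 13 (2S,3S,4S)-2-[(E)-but-2-enoyl]-5-[(tert-butyldimethylsilyl)oxy]-2-hydroxy-3-methyl-4-[(triethylsilyl)oxy]pentanal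
Conditions: (COCl)2, DMSO, CH2Cl2, −78 → −40 °C; Et3N, −78 → 0 °C
Reagents that add atoms: none
Why: Swern oxidation run directly on the silyl ether, in which the activated sulfonium salt cleaves and oxidises only the unhindered primary triethylsilyl ether while the secondary TES ether, the primary TBS ether and the tertiary alcohol stay.

Step 10
Reactants: 14 3-methylideneoxolan-2-one (α-methylene-γ-butyrolactone)
Product: 16 3-[(phenylsulfonyl)methyl]furan-2(5H)-one, via iodo sulfone 15 (not isolated)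
Conditions: PhSO2Na, I2, MeOH, rt; then Et3N, CH2Cl2, rt
Reagents that add atoms: sodium benzenesulfinate, [Na+].[O-]S(=O)c1ccccc1; iodine (stays only in 15), II
Why: Radical iodosulfonylation of the methacrylate-type alkene followed by dehydroiodination toward the ring CH2, the course known for methacrylates, gives the endocyclic allyl sulfone.

Step 11
Reactants: 16 3-[(phenylsulfonyl)methyl]furan-2(5H)-one
Product: 17 tert-butyl(dimethyl)({3-[(phenylsulfonyl)methyl]furan-2-yl}oxy)silane
Conditions: TBSOTf, Et3N, CH2Cl2, 0 °C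
Reagents that add atoms: tert-butyldimethylsilyl triflate, CC(C)(C)[Si](C)(C)OS(=O)(=O)C(F)(F)F
Why: Soft enolisation (O-silylation and γ-deprotonation of the butenolide) is driven by aromatisation to the 2-silyloxyfuran.

Step 12
Reactants: 13 (2S,3S,4S)-2-[(E)-but-2-enoyl]-5-[(tert-butyldimethylsilyl)oxy]-2-hydroxy-3-methyl-4-[(triethylsilyl)oxy]pentanal; 17 tert-butyl(dimethyl)({3-[(phenylsulfonyl)methyl]furan-2-yl}oxy)silane
Product: 18 (5R)-5-{(1S,2S,3S,4S)-2-[(E)-but-2-enoyl]-5-[(tert-butyldimethylsilyl)oxy]-1,2-dihydroxy-3-methyl-4-[(triethylsilyl)oxy]pentyl}-3-[(phenylsulfonyl)methyl]furan-2(5H)-one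
Conditions: MgBr2·OEt2 (excess), CH2Cl2, −78 → −20 °C; pH 7 buffer
Reagents that add atoms: none
Why: Vinylogous Mukaiyama aldol reaction, in which Lewis acid promotion gives the threo (syn) C5/C6 relationship through the open transition state and the Cram chelate of magnesium between the C1 hydroxyl and the formyl oxygen exposes the Si face flanked by the flat C2 acyl group and shields the face flanked by the branched C10 chain, which sets C5 (S) and C6 (R).

Step 13
Reactants: 18 (5R)-5-{(1S,2S,3S,4S)-2-[(E)-but-2-enoyl]-5-[(tert-butyldimethylsilyl)oxy]-1,2-dihydroxy-3-methyl-4-[(triethylsilyl)oxy]pentyl}-3-[(phenylsulfonyl)methyl]furan-2(5H)-one; 19 (S)-2-methylbutanoic acid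
Product: 20 (1S,2S,3S,4S)-2-[(E)-but-2-enoyl]-5-[(tert-butyldimethylsilyl)oxy]-2-hydroxy-3-methyl-1-{(2R)-5-oxo-4-[(phenylsulfonyl)methyl]-2,5-dihydrofuran-2-yl}-4-[(triethylsilyl)oxy]pentyl (2S)-2-methylbutanoate
Conditions: EDCI, DMAP, CH2Cl2, 0 °C → rt
Reagents that add atoms: none
Why: Steglich esterification acylates the secondary C5 hydroxyl and leaves the tertiary C1 hydroxyl, and carbodiimide activation avoids a ketene and so keeps the α-stereocentre of the acid.

Step 14
Reactants: 20 (1S,2S,3S,4S)-2-[(E)-but-2-enoyl]-5-[(tert-butyldimethylsilyl)oxy]-2-hydroxy-3-methyl-1-{(2R)-5-oxo-4-[(phenylsulfonyl)methyl]-2,5-dihydrofuran-2-yl}-4-[(triethylsilyl)oxy]pentyl (2S)-2-methylbutanoate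
Product: 21 (1S,2S,3S,4S)-2-[(E)-but-2-enoyl]-2,4,5-trihydroxy-3-methyl-1-{(2R)-5-oxo-4-[(phenylsulfonyl)methyl]-2,5-dihydrofuran-2-yl}pentyl (2S)-2-methylbutanoate
Conditions: HF·pyridine, pyridine, THF, 0 °C → rt
Reagents that add atoms: none
Why: Fluoride-mediated cleavage of both silyl ethers under buffered, weakly acidic conditions spares the base-sensitive γ-(acyloxyalkyl)butenolide and the ester.

Step 15
Reactants: 21 (1S,2S,3S,4S)-2-[(E)-but-2-enoyl]-2,4,5-trihydroxy-3-methyl-1-{(2R)-5-oxo-4-[(phenylsulfonyl)methyl]-2,5-dihydrofuran-2-yl}pentyl (2S)-2-methylbutanoate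
Product: 22 (1S,2S,3S,4S)-2-[(E)-but-2-enoyl]-2,4-dihydroxy-5-iodo-3-methyl-1-{(2R)-5-oxo-4-[(phenylsulfonyl)methyl]-2,5-dihydrofuran-2-yl}pentyl (2S)-2-methylbutanoate
Conditions: I2, PPh3, imidazole, THF, 0 °C
Reagents that add atoms: iodine, II
Why: Garegg–Samuelsson (Appel-type) iodination, in which the alkoxyphosphonium salt forms and is displaced (SN2) only at the primary C8 hydroxyl.

Step 16
Reactants: 22 (1S,2S,3S,4S)-2-[(E)-but-2-enoyl]-2,4-dihydroxy-5-iodo-3-methyl-1-{(2R)-5-oxo-4-[(phenylsulfonyl)methyl]-2,5-dihydrofuran-2-yl}pentyl (2S)-2-methylbutanoate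
Product: 23 (3aS,5R,6S,7S,8S,8aR)-7-[(E)-but-2-enoyl]-5,7-dihydroxy-6-methyl-3-methylidene-2-oxooctahydro-2H-cyclohepta[b]furan-8-yl (2S)-2-methylbutanoate (target CNP0331957.1)
Conditions: (Bu3Sn)2, di-tert-butyl hyponitrite (cat., portions), degassed PhH (5 mM), 60 °C
Reagents that add atoms: none
Why: Proposed new method: a tributylstannyl radical from the ditin abstracts iodine from C8, the primary β-hydroxyalkyl radical adds to C7 (the β-carbon of the butenolide), and the resulting C11 radical expels PhSO2• by β-scission of the C13–S bond, so that the ring, the C7 stereocentre and the C11=C13 methylene arise together on the unprotected substrate while PhSO2• regenerates the stannyl radical from the ditin in a chain that contains no hydrogen donor. The closest known reaction type is the ditin-mediated radical allylation of alkyl iodides with allyl sulfones and 2-(sulfonylmethyl)acrylates (SH2' addition–fragmentation), here made intramolecular and directed at the substituted terminus held inside a lactone ring; in polarity terms two electrophilic carbons, C8–I and the Michael carbon C7, are joined. The cycloheptane closes in the 7-exo-trig mode, with C7 attacked and C11 left outside the new ring. C7 is controlled by C6, because the five-atom tether starts on one face of the flat butenolide and can reach C7 only from that face (a trans junction would need a C5–C6–C7–C8 torsion near 120° in the transition state), so the cis-fused lactone results. The step needs chemoselectivity for C7 over the crotonoyl C4 (7-endo), the C2 carbonyl carbon (5-exo with acyl shift) and 1,5-hydrogen transfer from C5–H, and this is secured by the doubly activated, strained cis-alkene of the sulfonylmethyl butenolide, by the quaternary C1 that holds the enone s-cis with C4 turned away from C8, by the β-methyl group on C4, and by the absence of any hydrogen donor.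

## Compound list

1 | (E)-but-2-en-1-ol | C/C=C/CO | starting material
2 | [(2R,3R)-3-methyloxiran-2-yl]methanol | OC[C@H]1O[C@@H]1C | intermediate
3 | ethynyl(trimethyl)silane | C#C[Si](C)(C)C | starting material
4 | (2S,3R)-3-methyl-5-(trimethylsilyl)pent-4-yne-1,2-diol | OC[C@@H](O)[C@H](C)C#C[Si](C)(C)C | intermediate
5 | (2S,3R)-3-methylpent-4-yne-1,2-diol | OC[C@@H](O)[C@H](C)C#C | intermediate
6 | (2S,3R)-1-[(tert-butyldimethylsilyl)oxy]-3-methylpent-4-yn-2-ol | CC(C)(C)[Si](C)(C)OC[C@@H](O)[C@H](C)C#C | intermediate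
7 | (4R,5S)-5-{[(tert-butyldimethylsilyl)oxy]methyl}-4-methyl-3-methylideneoxolan-2-one | CC(C)(C)[Si](C)(C)OC[C@H]1OC(=O)C(=C)[C@H]1C | intermediate
8 | (3S,4S,5S)-5-{[(tert-butyldimethylsilyl)oxy]methyl}-3-hydroxy-3-(hydroxymethyl)-4-methyloxolan-2-one | CC(C)(C)[Si](C)(C)OC[C@H]1OC(=O)[C@@](O)(CO)[C@H]1C | intermediate
9 | (3S,4S,5S)-5-{[(tert-butyldimethylsilyl)oxy]methyl}-3-hydroxy-4-methyl-3-{[(triethylsilyl)oxy]methyl}oxolan-2-one | CC(C)(C)[Si](C)(C)OC[C@H]1OC(=O)[C@@](O)(CO[Si](CC)(CC)CC)[C@H]1C | intermediate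
10 | (E)-1-bromoprop-1-ene | C/C=C/Br | starting material
11 | (2E,5S,6S,7S)-8-[(tert-butyldimethylsilyl)oxy]-5,7-dihydroxy-6-methyl-5-{[(triethylsilyl)oxy]methyl}oct-2-en-4-one | CC(C)(C)[Si](C)(C)OC[C@@H](O)[C@H](C)[C@@](O)(C(=O)/C=C/C)CO[Si](CC)(CC)CC | intermediate
12 | (2E,5S,6S,7S)-8-[(tert-butyldimethylsilyl)oxy]-5-hydroxy-6-methyl-7-[(triethylsilyl)oxy]-5-{[(triethylsilyl)oxy]methyl}oct-2-en-4-one | CC(C)(C)[Si](C)(C)OC[C@@H](O[Si](CC)(CC)CC)[C@H](C)[C@@](O)(C(=O)/C=C/C)CO[Si](CC)(CC)CC | intermediate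
13 | (2S,3S,4S)-2-[(E)-but-2-enoyl]-5-[(tert-butyldimethylsilyl)oxy]-2-hydroxy-3-methyl-4-[(triethylsilyl)oxy]pentanal | CC(C)(C)[Si](C)(C)OC[C@@H](O[Si](CC)(CC)CC)[C@H](C)[C@@](O)(C(=O)/C=C/C)C=O | intermediate
14 | 3-methylideneoxolan-2-one | C=C1CCOC1=O | starting material
15 | 3-iodo-3-[(phenylsulfonyl)methyl]oxolan-2-one (racemic) | O=C1OCCC1(I)CS(=O)(=O)c1ccccc1 | intermediate
16 | 3-[(phenylsulfonyl)methyl]furan-2(5H)-one | O=C1OCC=C1CS(=O)(=O)c1ccccc1 | intermediate
17 | tert-butyl(dimethyl)({3-[(phenylsulfonyl)methyl]furan-2-yl}oxy)silane | CC(C)(C)[Si](C)(C)Oc1occc1CS(=O)(=O)c1ccccc1 | intermediate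
18 | (5R)-5-{(1S,2S,3S,4S)-2-[(E)-but-2-enoyl]-5-[(tert-butyldimethylsilyl)oxy]-1,2-dihydroxy-3-methyl-4-[(triethylsilyl)oxy]pentyl}-3-[(phenylsulfonyl)methyl]furan-2(5H)-one | CC(C)(C)[Si](C)(C)OC[C@@H](O[Si](CC)(CC)CC)[C@H](C)[C@@](O)(C(=O)/C=C/C)[C@@H](O)[C@@H]1OC(=O)C(CS(=O)(=O)c2ccccc2)=C1 | intermediate
19 | (S)-2-methylbutanoic acid | CC[C@H](C)C(=O)O | starting material
20 | (1S,2S,3S,4S)-2-[(E)-but-2-enoyl]-5-[(tert-butyldimethylsilyl)oxy]-2-hydroxy-3-methyl-1-{(2R)-5-oxo-4-[(phenylsulfonyl)methyl]-2,5-dihydrofuran-2-yl}-4-[(triethylsilyl)oxy]pentyl (2S)-2-methylbutanoate | CC(C)(C)[Si](C)(C)OC[C@@H](O[Si](CC)(CC)CC)[C@H](C)[C@@](O)(C(=O)/C=C/C)[C@@H](OC(=O)[C@@H](C)CC)[C@@H]1OC(=O)C(CS(=O)(=O)c2ccccc2)=C1 | intermediate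
21 | (1S,2S,3S,4S)-2-[(E)-but-2-enoyl]-2,4,5-trihydroxy-3-methyl-1-{(2R)-5-oxo-4-[(phenylsulfonyl)methyl]-2,5-dihydrofuran-2-yl}pentyl (2S)-2-methylbutanoate | OC[C@@H](O)[C@H](C)[C@@](O)(C(=O)/C=C/C)[C@@H](OC(=O)[C@@H](C)CC)[C@@H]1OC(=O)C(CS(=O)(=O)c2ccccc2)=C1 | intermediate
22 | (1S,2S,3S,4S)-2-[(E)-but-2-enoyl]-2,4-dihydroxy-5-iodo-3-methyl-1-{(2R)-5-oxo-4-[(phenylsulfonyl)methyl]-2,5-dihydrofuran-2-yl}pentyl (2S)-2-methylbutanoate | IC[C@@H](O)[C@H](C)[C@@](O)(C(=O)/C=C/C)[C@@H](OC(=O)[C@@H](C)CC)[C@@H]1OC(=O)C(CS(=O)(=O)c2ccccc2)=C1 | intermediate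
23 | (3aS,5R,6S,7S,8S,8aR)-7-[(E)-but-2-enoyl]-5,7-dihydroxy-6-methyl-3-methylidene-2-oxooctahydro-2H-cyclohepta[b]furan-8-yl (2S)-2-methylbutanoate | C=C1C(=O)O[C@@H]2[C@H]1C[C@@H](O)[C@H](C)[C@@](O)(C(=O)/C=C/C)[C@H]2OC(=O)[C@@H](C)CC | target

## Step count and risks

Total step count: 16. Longest linear sequence: 14 steps (steps 1–9 and 12–16).

Steps most likely to fail:

1. **Step 16 (Proposed new method).**
   - What may go wrong: the 7-exo closure may be too slow. Then 5-exo attack of the C8 radical on the C2 carbonyl carbon with 1,4-acyl shift, 1,5-hydrogen transfer from C5–H, or addition of chain radicals to the freshly formed methylene lactone could take over.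
   - Fallback: known polar chemistry with C9 at the ketone level; it sets out from 22 and comes back at 23. Dess–Martin oxidation of 22 should give the α-iodo ketone F1. Activated zinc in THF (Reformatsky-type insertion) should give the regiodefined C8 zinc enolate. This enolate closes the same C7–C8 bond by intramolecular Michael addition, and the lactone enolate then loses benzenesulfinate (E1cB) to give the 9-oxo lactone F2. Evans–Saksena reduction (Me4NBH(OAc)3, MeCN–AcOH, −30 °C), with hydride delivered from boron bound to the C1 hydroxyl, should give the 1,3-anti diol 23.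

2. **Step 12.**
   - What may go wrong: chelate control may be lost, through a competing six-membered chelate via the C2 carbonyl or through an open transition state, giving poor facial selectivity at C5/C6. A Lewis-acid-induced α-ketol (acyl) shift of the α-hydroxy-β-keto aldehyde is also possible.
   - Fallback: reagent control and a metathesis-built lactone ring; it sets out from 13 and comes back at 20. Brown alkoxyallylboration of 13 uses the (Z)-γ-(4-methoxyphenoxy)allyl-diisopinocampheylborane made from allyl 4-methoxyphenyl ether, s-BuLi and (−)-Ipc2BOMe (Si-face attack, non-oxidative ethanolamine work-up). It should give the syn C5-hydroxy C6-aryl ether F3. Steglich esterification with 19 should give the C5 ester F4. Buffered ceric ammonium nitrate should remove the aryl group to give the allylic alcohol F5. Acylation with 2-[(phenylsulfonyl)methyl]acrylic acid (DCC, DMAP) should give the diene ester F6. Ring-closing metathesis (Grubbs second-generation catalyst, CH2Cl2, reflux) should close the butenolide and give 20.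

3. **Step 8.**
   - What may go wrong: attack on the hindered lactone carbonyl next to the lithium alkoxide may be sluggish. The tetrahedral intermediate may collapse early and allow a second addition. O-to-O silyl migration may occur.
   - Fallback: acyl transfer in two stages through a Weinreb amide; it sets out from 9 and comes back at 12. Aminolysis of 9 with MeNH(OMe)·HCl/Me3Al should give the hydroxy Weinreb amide F7. Silylation (TESCl, imidazole) should give the C9 silyl ether F8. (E)-Prop-1-enyllithium or the corresponding Grignard reagent should then stop at the ketone 12 because of the chelated tetrahedral intermediate.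

## Further compounds

F1 | step 16 | α-iodo ketone (C9 ketone of 22) | ICC(=O)[C@H](C)[C@@](O)(C(=O)/C=C/C)[C@@H](OC(=O)[C@@H](C)CC)[C@@H]1OC(=O)C(CS(=O)(=O)c2ccccc2)=C1
F2 | step 16 | 9-oxo lactone (C9 ketone of 23) | C=C1C(=O)O[C@@H]2[C@H]1CC(=O)[C@H](C)[C@@](O)(C(=O)/C=C/C)[C@H]2OC(=O)[C@@H](C)CC
F3 | step 12 | syn C5-hydroxy C6-(4-methoxyphenyl) ether with C7 vinyl group | CC(C)(C)[Si](C)(C)OC[C@@H](O[Si](CC)(CC)CC)[C@H](C)[C@@](O)(C(=O)/C=C/C)[C@@H](O)[C@H](Oc1ccc(OC)cc1)C=C
F4 | step 12 | C5 (S)-2-methylbutanoate of F3 | CC(C)(C)[Si](C)(C)OC[C@@H](O[Si](CC)(CC)CC)[C@H](C)[C@@](O)(C(=O)/C=C/C)[C@@H](OC(=O)[C@@H](C)CC)[C@H](Oc1ccc(OC)cc1)C=C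
F5 | step 12 | C6 allylic alcohol | CC(C)(C)[Si](C)(C)OC[C@@H](O[Si](CC)(CC)CC)[C@H](C)[C@@](O)(C(=O)/C=C/C)[C@@H](OC(=O)[C@@H](C)CC)[C@H](O)C=C
F6 | step 12 | C6 2-[(phenylsulfonyl)methyl]acrylate (diene ester) | CC(C)(C)[Si](C)(C)OC[C@@H](O[Si](CC)(CC)CC)[C@H](C)[C@@](O)(C(=O)/C=C/C)[C@@H](OC(=O)[C@@H](C)CC)[C@H](OC(=O)C(=C)CS(=O)(=O)c1ccccc1)C=C
F7 | step 8 | hydroxy Weinreb amide | CC(C)(C)[Si](C)(C)OC[C@@H](O)[C@H](C)[C@@](O)(C(=O)N(C)OC)CO[Si](CC)(CC)CC
F8 | step 8 | C9 triethylsilyl ether of F7 | CC(C)(C)[Si](C)(C)OC[C@@H](O[Si](CC)(CC)CC)[C@H](C)[C@@](O)(C(=O)N(C)OC)CO[Si](CC)(CC)CC
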